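**Plan**

- Remark on the chemistry: the target has no stereogenic element, so there is no enantiomer to select. The two sp3 centres made in the annulation are racemic and are erased on aromatisation.
- Enabling feature: ring B carries CO2H at C1, OH at C2 and C4, the depside oxygen at C3 and propyl at C6. This is a β-resorcylate made of a malonate unit (C1, C2, carboxyl) and a seven-carbon enone (C3–C6 plus propyl) whose α'-carbon C3 already bears the ring A carboxylate.
- Cuts: ring B bonds C1–C6 and C2–C3 (Michael–Claisen), then the O–CH2 bond of the acyloxymethyl ketone (carboxylate SN2), the enone C=C (Wittig), and the ring A carboxyl carbon back to divarinol (formylation).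
- Forward: the ring A acid is made from divarinol in four steps and O-alkylated with a chloro enone made in one step. Ring B is then grown on this ester, dehydrogenated to the arene, and both benzyl groups are removed last.

Key step: step 7

**Route**

Step 1
Reactants: 1 5-propylbenzene-1,3-diol (divarinol)
Product: 3 2,4-dihydroxy-6-propylbenzaldehyde, via aryl iminium chloride 2 (not isolated)
Conditions: POCl3, DMF, MeCN, 0 °C → rt; then H2O, 50 °C
Reagents that add atoms: N,N-dimethylformamide CN(C)C=O; water O
Why: Vilsmeier–Haack formylation of a 5-alkylresorcinol should attack the ring position ortho to one hydroxyl and para to the other (as with orcinol), and hydrolysis of the iminium salt then frees the aldehyde.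

Step 2
Reactants: 3 2,4-dihydroxy-6-propylbenzaldehyde
Product: 4 4-(benzyloxy)-2-hydroxy-6-propylbenzaldehyde
Conditions: BnBr (1.05 equiv), K2CO3, acetone, reflux
Reagents that add atoms: benzyl bromide BrCc1ccccc1
Why: Williamson etherification should be selective for the 4-hydroxyl because the 2-hydroxyl is held in a hydrogen bond to the formyl group and is less acidic and less nucleophilic.

Step 3
Reactants: 4 4-(benzyloxy)-2-hydroxy-6-propylbenzaldehyde
Product: 5 4-(benzyloxy)-2-methoxy-6-propylbenzaldehyde
Conditions: MeI (excess), K2CO3, DMF, rt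
Reagents that add atoms: iodomethane CI
Why: Williamson methylation in a dipolar aprotic solvent with excess iodomethane should alkylate the remaining chelated phenol, the only acidic site left.

Step 4
Reactants: 5 4-(benzyloxy)-2-methoxy-6-propylbenzaldehyde
Product: 6 4-(benzyloxy)-2-methoxy-6-propylbenzoic acid
Conditions: NaClO2, NaH2PO4, 2-methylbut-2-ene, t-BuOH/THF/H2O, 0 °C → rt
Reagents that add atoms: sodium chlorite [Na+].[O-]Cl=O
Why: Pinnick oxidation should convert the hindered, electron-rich aldehyde to the acid while the alkene scavenger removes hypochlorous acid before it can chlorinate the dialkoxyarene.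

Step 5
Reactants: 7 butanal; 8 1-chloro-3-(triphenylphosphoranylidene)propan-2-one
Product: 9 (E)-1-chlorohept-3-en-2-one
Conditions: THF, 60 °C
Reagents that add atoms: none
Why: Wittig olefination with a carbonyl-stabilised ylide should give the E-enone and leaves the chloromethyl ketone untouched.

Step 6
Reactants: 6 4-(benzyloxy)-2-methoxy-6-propylbenzoic acid; 9 (E)-1-chlorohept-3-en-2-one
Product: 10 (E)-2-oxohept-3-en-1-yl 4-(benzyloxy)-2-methoxy-6-propylbenzoate
Conditions: Cs2CO3 (0.5 equiv), MeOH/H2O, evaporate; then 9 (1.2 equiv), NaI (cat.), DMF, rt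
Reagents that add atoms: none
Why: SN2 alkylation of a caesium carboxylate by an α-chloro ketone (iodide-catalysed) forms the ester at oxygen, so the di-ortho-substitution that blocks acyl substitution at this carboxyl group does not matter.

Step 7
Reactants: 10 (E)-2-oxohept-3-en-1-yl 4-(benzyloxy)-2-methoxy-6-propylbenzoate; 11 dibenzyl malonate
Product: 13 benzyl 3-{[4-(benzyloxy)-2-methoxy-6-propylbenzoyl]oxy}-4-hydroxy-2-oxo-6-propylcyclohex-3-ene-1-carboxylate (racemic; enol tautomers), via Michael adduct 12 (not isolated)
Conditions: 11 (1.1 equiv), t-BuOK (1.1 equiv), THF, 0 °C; add 10, 0 °C → rt (40 °C if ring closure lags); 1 M HCl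
Reagents that add atoms: none
Why: Proposed new method: potassium dibenzyl malonate should add in conjugate fashion to the E-enone at the propyl-bearing carbon (future C6), and proton transfer through t-BuOH then gives the ketone enolate on the acyloxymethyl side, the more acidic α-position and the only one that can reach a malonate carbonyl through a six-membered transition state; its C-acylation expels benzyloxide, which is consumed at once by deprotonating the acidic 2-acyloxy-1,3-dione, so the sequence is driven to 13. The closest known reaction type is the alkoxide-mediated Michael–Claisen (Dieckmann) annulation of malonates with alk-3-en-2-ones, including α'-alkyl enones, to 6-alkyl dihydroresorcylates; what is new is that the Claisen donor is an α-acyloxy ketone enolate. The ring closes in 6-exo-trig mode, C1–C6 forming in the Michael stage and C2–C3 in the Claisen stage. C1 and C6 arise racemic (trans expected under equilibration) and need no control because both become sp2 in step 8. The selectivity required is C-acylation at a malonate ester in preference to attack on, migration of or loss of the ring A acyl group, and it is secured by the 2-methoxy and 6-propyl groups flanking that carbonyl and by the absence of alcohol solvent or free alkoxide.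

Step 8
Reactants: 13 benzyl 3-{[4-(benzyloxy)-2-methoxy-6-propylbenzoyl]oxy}-4-hydroxy-2-oxo-6-propylcyclohex-3-ene-1-carboxylate
Product: 16 benzyl 3-{[4-(benzyloxy)-2-methoxy-6-propylbenzoyl]oxy}-2,4-dihydroxy-6-propylbenzoate, via C1 phenylselenide 14 (not isolated), via C1 selenoxide 15 (not isolated)
Conditions: LDA (2.2 equiv), THF, −78 → −40 °C; PhSeBr (1.1 equiv), −78 °C; AcOH, then 30% H2O2, 0 °C → rt
Reagents that add atoms: none
Why: Enolate selenenylation followed by selenoxide syn-elimination: the dianion should form at C1 (acidified by the ester and the C2 carbonyl), PhSeBr should enter anti to the C6 propyl group so that the selenoxide has the C6 hydrogen syn, and the resulting C1=C6 dienone tautomerises irreversibly to the resorcylate without any electrophilic halogen that could attack ring A (selenenylation at C5 instead would converge on the same arene).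

Step 9
Reactants: 16 benzyl 3-{[4-(benzyloxy)-2-methoxy-6-propylbenzoyl]oxy}-2,4-dihydroxy-6-propylbenzoate
Product: 17 3-[(4-hydroxy-2-methoxy-6-propylbenzoyl)oxy]-2,4-dihydroxy-6-propylbenzoic acid (target, achiral)
Conditions: H2 (1 atm), 10% Pd/C, EtOAc, rt
Reagents that add atoms: none
Why: Catalytic hydrogenolysis should cleave the benzyl ether and the benzyl ester under neutral conditions that leave the hindered depside ester and the aryl methyl ether intact and give no opportunity for base-induced acyl migration.

**Compound list**

1 | 5-propylbenzene-1,3-diol (divarinol) | CCCc1cc(O)cc(O)c1 | starting material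
2 | N-[(2,4-dihydroxy-6-propylphenyl)methylidene]-N-methylmethanaminium chloride | CCCc1cc(O)cc(O)c1C=[N+](C)C.[Cl-] | intermediate (not isolated)
3 | 2,4-dihydroxy-6-propylbenzaldehyde | CCCc1cc(O)cc(O)c1C=O | intermediate
4 | 4-(benzyloxy)-2-hydroxy-6-propylbenzaldehyde | CCCc1cc(OCc2ccccc2)cc(O)c1C=O | intermediate
5 | 4-(benzyloxy)-2-methoxy-6-propylbenzaldehyde | CCCc1cc(OCc2ccccc2)cc(OC)c1C=O | intermediate
6 | 4-(benzyloxy)-2-methoxy-6-propylbenzoic acid | CCCc1cc(OCc2ccccc2)cc(OC)c1C(=O)O | intermediate
7 | butanal | CCCC=O | starting material
8 | 1-chloro-3-(triphenylphosphoranylidene)propan-2-one | ClCC(=O)C=P(c1ccccc1)(c1ccccc1)c1ccccc1 | starting material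
9 | (E)-1-chlorohept-3-en-2-one | CCC/C=C/C(=O)CCl | intermediate
10 | (E)-2-oxohept-3-en-1-yl 4-(benzyloxy)-2-methoxy-6-propylbenzoate | CCCc1cc(OCc2ccccc2)cc(OC)c1C(=O)OCC(=O)/C=C/CCC | intermediate
11 | dibenzyl malonate | O=C(CC(=O)OCc1ccccc1)OCc1ccccc1 | starting material
12 | dibenzyl 2-(1-{[4-(benzyloxy)-2-methoxy-6-propylbenzoyl]oxy}-2-oxoheptan-4-yl)propanedioate (racemic) | CCCc1cc(OCc2ccccc2)cc(OC)c1C(=O)OCC(=O)CC(CCC)C(C(=O)OCc1ccccc1)C(=O)OCc1ccccc1 | intermediate (not isolated)
13 | benzyl 3-{[4-(benzyloxy)-2-methoxy-6-propylbenzoyl]oxy}-4-hydroxy-2-oxo-6-propylcyclohex-3-ene-1-carboxylate (racemic; enol tautomers) | CCCC1CC(O)=C(OC(=O)c2c(CCC)cc(OCc3ccccc3)cc2OC)C(=O)C1C(=O)OCc1ccccc1 | intermediate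
14 | benzyl 3-{[4-(benzyloxy)-2-methoxy-6-propylbenzoyl]oxy}-4-hydroxy-2-oxo-1-(phenylselanyl)-6-propylcyclohex-3-ene-1-carboxylate (racemic; SePh expected anti to propyl) | CCCC1CC(O)=C(OC(=O)c2c(CCC)cc(OCc3ccccc3)cc2OC)C(=O)C1([Se]c4ccccc4)C(=O)OCc5ccccc5 | intermediate (not isolated)
15 | benzyl 3-{[4-(benzyloxy)-2-methoxy-6-propylbenzoyl]oxy}-4-hydroxy-2-oxo-1-(phenylseleninyl)-6-propylcyclohex-3-ene-1-carboxylate (racemic) | CCCC1CC(O)=C(OC(=O)c2c(CCC)cc(OCc3ccccc3)cc2OC)C(=O)C1([Se](=O)c4ccccc4)C(=O)OCc5ccccc5 | intermediate (not isolated)
16 | benzyl 3-{[4-(benzyloxy)-2-methoxy-6-propylbenzoyl]oxy}-2,4-dihydroxy-6-propylbenzoate | CCCc1cc(OCc2ccccc2)cc(OC)c1C(=O)Oc1c(O)cc(CCC)c(C(=O)OCc2ccccc2)c1O | intermediate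
17 | 3-[(4-hydroxy-2-methoxy-6-propylbenzoyl)oxy]-2,4-dihydroxy-6-propylbenzoic acid | CCCc1cc(O)cc(OC)c1C(=O)Oc1c(O)cc(CCC)c(C(=O)O)c1O | target

**Count and risks**

Total steps: 9. Longest linear sequence: 8 steps (steps 1–4 and 6–9 from divarinol); step 5 is a one-step side branch.

Steps most likely to fail:

1. Step 7 (proposed new method). The acyloxymethyl enolate may not close on carbon: the sequence may stall at the Michael adduct, the ring A acyl group may shift or be expelled, or the malonate carbanion may displace the carboxylate to give a cyclopentanone. The fallback builds ring B first and installs the C3–O bond afterwards, using known reactions only. It sets out from dibenzyl malonate 11 and acid 6. The parent Michael–Claisen annulation of 11 with commercial (E)-hept-3-en-2-one F1 (t-BuOK, THF) should give benzyl 4-hydroxy-2-oxo-6-propylcyclohex-3-ene-1-carboxylate F2. Regitz diazo transfer (4-acetamidobenzenesulfonyl azide, Et3N, MeCN) at C3, the only methylene between two carbonyls, should give benzyl 3-diazo-2,4-dioxo-6-propylcyclohexane-1-carboxylate F3. Rh2(OAc)4-catalysed O–H insertion of the carbenoid into acid 6 (CH2Cl2, reflux) then forms the C3 ester and returns to the route at 13.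

2. Step 8. The second deprotonation may be incomplete, selenium may be delivered to C3 or to oxygen, selenium placed syn to the propyl group would leave no syn hydrogen for elimination, and selenenic acid may attack the new resorcinol ring. The fallback replaces enolate functionalisation by direct hydride abstraction: 13 is heated with DDQ (1.2 equiv) in 1,4-dioxane at 80 °C to give 16. No new compound arises on this path (F0), and it returns to the route at 16.

3. Step 6. Chloro enone 9 is volatile, base-sensitive and a double electrophile, so loss on handling, oligomerisation or conjugate addition may compete with the SN2 displacement. The fallback inverts the order of the two bond formations. The caesium salt of acid 6 is alkylated with ylide 8 itself (NaI cat., DMF, 50 °C) to give 2-oxo-3-(triphenylphosphoranylidene)propyl 4-(benzyloxy)-2-methoxy-6-propylbenzoate F4. Wittig reaction of F4 with butanal 7 (toluene, 80 °C) then gives the E-enone and returns to the route at 10.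

**Further compounds**

F1 | step 7 | (E)-hept-3-en-2-one | CCC/C=C/C(C)=O
F2 | step 7 | benzyl 4-hydroxy-2-oxo-6-propylcyclohex-3-ene-1-carboxylate (racemic; enol tautomers) | CCCC1CC(O)=CC(=O)C1C(=O)OCc1ccccc1
F3 | step 7 | benzyl 3-diazo-2,4-dioxo-6-propylcyclohexane-1-carboxylate (racemic) | CCCC1CC(=O)C(=[N+]=[N-])C(=O)C1C(=O)OCc1ccccc1
F0 | step 8 | none | none
F4 | step 6 | 2-oxo-3-(triphenylphosphoranylidene)propyl 4-(benzyloxy)-2-methoxy-6-propylbenzoate | CCCc1cc(OCc2ccccc2)cc(OC)c1C(=O)OCC(=O)C=P(c1ccccc1)(c1ccccc1)c1ccccc1
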